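- If ring forms in proportion to the starting material, and quenched substrate in proportion to the starting material times the protic impurity, then starting material drops out of their ratio, and each mole per litre of ring cuts the impurity left by one fixed factor.

| flask | starting material | protic impurity | remark | time |
|---|---|---|---|---|
| midnight | 1 M (in portions, 4) | 0.067 M | run made earlier; portions every 80 s |  |
| spring | 1 M (in portions, 4) | 0.15 M | run made earlier; portions every 80 s |  |
| dusk | 0.50 M (in portions, 4) | 0.10 M | run made earlier; portions every 80 s |  |
| flask | 1.0 M (in portions, 4) | 0.100 M | the portions of starting material follow each other after 80 s, the first at the start | 10 min |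

- midnight (time / min: ring / %, quenched substrate / %): 0.667: 7, 0; 1.33: 8, 0; 3.00: 32, 10; 8.00: 76, 2
- spring (time / min: ring / %, quenched substrate / %): 1.00: 8, 5; 3.00: 31, 12; 5.00: 58, 13; 8.00: 70, 11
- dusk (time / min: ring / %, quenched substrate / %): 0.667: 8, 3; 1.33: 11, 4; 3.00: 31, 7; 8.00: 74, 13

(standard deviation of a reading: 2 percentage points)

- percentages count the starting material that a species holds: one open dimer counts as two

- concentration of ring at 10 min, in M
- concentration of quenched substrate at 10 min, in M
- concentration of open dimer at 10 min, in M

- Read at 3.00 min, the logarithm ln(impurity charged / impurity left) per mole per litre of ring is 5.19 L mol⁻¹ in the spring run and 2.78 L mol⁻¹ in the dusk run.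
- The midnight run is left out, since its reading at that time, 0.100 M, is more than its charge of 0.067 M.
- The mean, 3.99 L mol⁻¹, is our quench coefficient, a selectivity factor between impurity and ring.
- First pass: the midnight and spring runs, which hold the flask's charge of starting material but other charges of impurity, average 0.730 M of ring at 8.00 min, so for the flask at that ring the coefficient gives 0.0945 M of quenched substrate.
- Second pass: putting that back leaves 0.175 M unfinished in the flask. The readings of the spring run show its unfinished material falling at about 0.141 min⁻¹, so for the flask at 10 min we reckon ring at 0.773 M and quenched substrate at 0.0954 M.
- The weak link is the coefficient itself: taken singly, the dusk and spring readings give 0.0883 M and 0.0982 M for the flask.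
- The forecast gives 0.77 M of ring, 0.08 M of quenched substrate and 0.06 M of open dimer, on the ground that “Quenched substrate is capped by the impurity.” Our quenched substrate is higher than its figure.

The flask gives 0.802 M of ring, 0.0965 M of quenched substrate and 0.0391 M of open dimer.

    2 starting material ⇌ open dimer (K = 2.60 L mol⁻¹, k = 0.00370 L mol⁻¹ s⁻¹)
    starting material + protic impurity → quenched substrate (k = 0.0380 L mol⁻¹ s⁻¹)
    starting material → ring (k = 0.00910 s⁻¹)

With the flask's ring put in, the quench coefficient gives 0.0959 M of quenched substrate, against the 0.0965 M that stands there. The neighbouring flask is charged with 0.025 M of protic impurity, a quarter of the flask's charge, and at 10 min it holds 0.861 M of ring. The same coefficient, with that ring, gives 0.0242 M of quenched substrate for the neighbouring flask, and that flask holds 0.0243 M.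

(The numbers in the tables were computed for substances that don't exist.)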